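**Retrosynthetic overview**
- C=CHBr last: the Z-alkenyl bromide comes from an E-alkenylsilane by phenol-assisted bromoetherification and fluoride-induced anti-elimination (Si replaced by Br with inversion of alkene geometry).
- Cyclopentane (the only ring built; the arene is bought): C2–C3 bond by aryloxide-directed, titanium-mediated reductive cyclization of a 1,6-enyne, which sets C2 relative to C1.
- Quaternary C1 (first stereocentre): aryl–C1 bond by a catalytic enantioselective aromatic Claisen rearrangement of an E-allyl aryl ether under a confined chiral Brønsted acid (new reaction).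
- Allyl aryl ether: Mitsunobu C–O bond; the E-allylic alcohol comes from Horner–Wadsworth–Emmons olefination and ester reduction of an alkynyl methyl ketone; the alkyne is C-silylated.
- Ring order: benzene ring purchased, cyclopentane closed in step 6, a transient O-bridged ring formed and reopened within step 7.

Assumption: 1, 2, 5 and all reagents are purchased; both enantiomers of the acid catalyst are available and the one that gives (R)-9 is taken.

Step 1
Reactants: 1 hex-5-yn-2-one; 2 triethyl phosphonoacetate
Product: 3 ethyl (2E)-3-methylhept-2-en-6-ynoate
Conditions: NaH, THF, 0 °C to rt; minor Z isomer removed by chromatography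
Reagents that add atoms: none
Why: Horner–Wadsworth–Emmons olefination of the methyl ketone gives the trisubstituted enoate mainly as the E isomer (about 5:1 expected), and the Z isomer must be removed because alkene geometry later decides the sense of induction.

Step 2
Reactants: 3 ethyl (2E)-3-methylhept-2-en-6-ynoate
Product: 4 (2E)-3-methylhept-2-en-6-yn-1-ol
Conditions: i-Bu2AlH (2.2 equiv), CH2Cl2, −78 °C
Reagents that add atoms: none
Why: 1,2-Reduction of the enoate by the aluminium hydride gives the allylic alcohol without touching the alkyne or the alkene geometry (ester reduction).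

Step 3
Reactants: 4 (2E)-3-methylhept-2-en-6-yn-1-ol; 5 4-bromo-3-methylphenol
Product: 6 1-bromo-2-methyl-4-{[(2E)-3-methylhept-2-en-6-yn-1-yl]oxy}benzene
Conditions: PPh3, DIAD, THF, 0 °C to rt
Reagents that add atoms: none
Why: Mitsunobu etherification, in which the phenol displaces the activated primary allylic alcohol by SN2 and the E-alkene is retained; no stereocentre is formed.

Step 4
Reactants: 6 1-bromo-2-methyl-4-{[(2E)-3-methylhept-2-en-6-yn-1-yl]oxy}benzene
Product: 7 [(5E)-7-(4-bromo-3-methylphenoxy)-5-methylhept-5-en-1-yn-1-yl]trimethylsilane
Conditions: EtMgBr, THF, 0 to 40 °C; then Me3SiCl, 0 °C to rt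
Reagents that add atoms: chlorotrimethylsilane, C[Si](C)(C)Cl
Why: Deprotonation of the terminal alkyne and C-silylation of the alkynyl Grignard reagent; the aryl bromide and allyl ether are inert, and the silyl group later controls the titanium cyclization and serves as the handle for bromine.

Step 5
Reactants: 7 [(5E)-7-(4-bromo-3-methylphenoxy)-5-methylhept-5-en-1-yn-1-yl]trimethylsilane
Product: 9 4-bromo-5-methyl-2-[(3R)-3-methyl-7-(trimethylsilyl)hept-1-en-6-yn-3-yl]phenol, via ortho-dienone 8 (not isolated)
Conditions: IDPi (BINOL-derived imidodiphosphorimidate Brønsted acid, 3,3′-diaryl, N-triflyl; 5 mol %, enantiomer giving (R)-9), cyclohexane–CH2Cl2 4:1, 5 Å MS, −20 °C to rt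
Reagents that add atoms: none
Why: Proposed new method: catalytic enantioselective aromatic Claisen rearrangement under a confined chiral Brønsted acid. The acid hydrogen-bonds to (partly protonates) the ether oxygen and stabilises the phenol-like oxygen of the polarised chair [3,3] transition state, the charge acceleration known for strong achiral acids, so the shift should run far below the thermal threshold (above 150 °C) and no racemic background exists. The E-alkene fixes which γ-substituent is axial, the chiral anion cavity selects one enantiotopic face of the γ-carbon and so sets C1 as R, the tight ion pair keeps the two fragments together and directs bonding to the less hindered ortho carbon (para to the methyl group; the para position is blocked by Br), and tautomerisation of dienone 8 releases the catalyst. Closest known reaction types: thermal and strong-acid-accelerated aromatic Claisen rearrangement, hydrogen-bond-donor-catalysed enantioselective Claisen rearrangement of allyl vinyl ethers, and aromatic Claisen rearrangement promoted by stoichiometric chiral boron Lewis acids.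

Step 6
Reactants: 9 4-bromo-5-methyl-2-[(3R)-3-methyl-7-(trimethylsilyl)hept-1-en-6-yn-3-yl]phenol
Product: 11 4-bromo-2-{(1R,2R,3E)-1,2-dimethyl-3-[(trimethylsilyl)methylidene]cyclopentyl}-5-methylphenol, via titanacyclopentene 10 (not isolated)
Conditions: Ti(OiPr)4 (1.2 equiv), i-PrMgCl (3.3 equiv), Et2O, −78 to −30 °C; then H2O
Reagents that add atoms: none
Why: Titanium alkoxide-mediated reductive enyne cyclization; the first equivalent of Grignard reagent makes the phenoxide, which exchanges onto titanium, and the divalent titanium–propene complex formed from the other two binds the silylalkyne and inserts the vinyl group to give titanacyclopentene 10. Because titanium stays tied to the ortho-aryloxide (7-membered chelate), the CH2–Ti carbon lies on the aryl face, which sets C2 with the future methyl cis to the aryl group (1R,2R). Protonolysis of both Ti–C bonds with retention gives the E-alkenylsilane (Si cis to C4).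

Step 7
Reactants: 11 4-bromo-2-{(1R,2R,3E)-1,2-dimethyl-3-[(trimethylsilyl)methylidene]cyclopentyl}-5-methylphenol
Product: 13 4-bromo-2-[(1R,2R,3Z)-3-(bromomethylidene)-1,2-dimethylcyclopentyl]-5-methylphenol, via bridged bromo ether 12 (not isolated)
Conditions: NBS (1.05 equiv), CH2Cl2, −78 to −20 °C; then Bu4NF, THF, 0 °C
Reagents that add atoms: N-bromosuccinimide, O=C1CCC(=O)N1Br
Why: Bromoetherification, with anti addition of Br at the silyl-bearing carbon and the phenol oxygen at the β-silyl-stabilised C3, followed by fluoride-induced anti β-elimination of Me3Si and aryloxide (the reaction type of fluoride cleavage of 2-silylethyl ethers). The net result is bromodesilylation with inversion of alkene geometry, E-silane to Z-bromide (Br cis to C2), with C1 and C2 untouched.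

**Compound list**
1 | hex-5-yn-2-one | CC(=O)CCC#C | starting material
2 | triethyl phosphonoacetate | CCOC(=O)CP(=O)(OCC)OCC | starting material
3 | ethyl (2E)-3-methylhept-2-en-6-ynoate | CCOC(=O)/C=C(\C)CCC#C | intermediate
4 | (2E)-3-methylhept-2-en-6-yn-1-ol | OC/C=C(\C)CCC#C | intermediate
5 | 4-bromo-3-methylphenol | Cc1cc(O)ccc1Br | starting material
6 | 1-bromo-2-methyl-4-{[(2E)-3-methylhept-2-en-6-yn-1-yl]oxy}benzene | Cc1cc(OC/C=C(\C)CCC#C)ccc1Br | intermediate
7 | [(5E)-7-(4-bromo-3-methylphenoxy)-5-methylhept-5-en-1-yn-1-yl]trimethylsilane | Cc1cc(OC/C=C(\C)CCC#C[Si](C)(C)C)ccc1Br | intermediate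
8 | ortho-dienone: 4-bromo-3-methyl-6-[(3R)-3-methyl-7-(trimethylsilyl)hept-1-en-6-yn-3-yl]cyclohexa-2,4-dien-1-one (ring C6 epimer not defined; lost on tautomerisation) | CC1=CC(=O)C([C@](C=C)(C)CCC#C[Si](C)(C)C)C=C1Br | intermediate (not isolated)
9 | 4-bromo-5-methyl-2-[(3R)-3-methyl-7-(trimethylsilyl)hept-1-en-6-yn-3-yl]phenol | Cc1cc(O)c([C@](C=C)(C)CCC#C[Si](C)(C)C)cc1Br | intermediate
10 | titanacyclopentene: tetravalent titanium bonded to the phenoxide O, to the CH2 on ring C2 (cis to aryl), to the silyl-bearing alkenyl carbon and to one isopropoxide | Cc1cc2c(cc1Br)[C@]1(C)CCC3=C([Si](C)(C)C)[Ti](OC(C)C)(O2)C[C@@H]31 | intermediate (not isolated)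
11 | 4-bromo-2-{(1R,2R,3E)-1,2-dimethyl-3-[(trimethylsilyl)methylidene]cyclopentyl}-5-methylphenol | Cc1cc(O)c([C@]2(C)CC/C(=C\[Si](C)(C)C)[C@@H]2C)cc1Br | intermediate
12 | bridged bromo ether: benzo-fused 2-oxabicyclo[3.2.1]octane in which the phenol O is bonded to former C3 (cis to the aryl ring) and C3 carries CH(Br)SiMe3 | Cc1cc2c(cc1Br)[C@]1(C)CC[C@@](O2)([C@H](Br)[Si](C)(C)C)[C@@H]1C | intermediate (not isolated)
13 | 4-bromo-2-[(1R,2R,3Z)-3-(bromomethylidene)-1,2-dimethylcyclopentyl]-5-methylphenol | Cc1cc(O)c([C@]2(C)CC/C(=C/Br)[C@@H]2C)cc1Br | target

**Step count**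
Total steps: 7. Longest linear sequence: 7 (1 to 13).

**Steps most likely to fail**

Step 5 (the new reaction). Risks are ionisation of the γ,γ-disubstituted allyl ether to give the achiral [1,3]-shifted (linear) phenol, acid-induced cyclisation of 9 onto its vinyl group, and low enantioselectivity. Fallback with known chemistry: starting from 7, the uncatalysed thermal aromatic Claisen rearrangement (N,N-diethylaniline, 170–180 °C) gives racemic material, that is 9 together with its mirror image 4-bromo-5-methyl-2-[(3S)-3-methyl-7-(trimethylsilyl)hept-1-en-6-yn-3-yl]phenol F1. The two are separated by preparative chiral-phase SFC and the route is rejoined at 9.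

Step 6. The C2 configuration (methyl cis to aryl) is the contra-steric one and rests entirely on the aryloxide–titanium chelate. If the alkene inserts before the phenoxide is bound to titanium, the C2 epimer will form in roughly equal amount. Fallback: starting from 9, hydrogen-mediated reductive enyne cyclization with a cationic rhodium catalyst ([Rh(cod)2]OTf, (R)- or (S)-BINAP, H2 1 atm, ClCH2CH2Cl, rt) forms the same bond through a rhodacyclopentene, so that C2 is set by the chiral ligand (matched enantiomer found by screen) and not by the tether. This rejoins the route at 11 and makes no new compound (F0).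

Step 7. Risks are bromination of the free ortho position of the phenol, and direct ipso-bromodesilylation with retention through the open β-silyl cation, which would give the E-bromide. Fallback: starting from 9, titanacyclopentene 10 is made as in step 6 but quenched in two stages, s-BuOH (1 equiv, −78 °C) for the alkyl–titanium bond and then NBS for the alkenyl–titanium bond (retention). This gives 4-bromo-2-{(1R,2R,3Z)-3-[bromo(trimethylsilyl)methylidene]-1,2-dimethylcyclopentyl}-5-methylphenol F2, in which Br already sits cis to C2. Protodesilylation of this 1-bromo-1-silylalkene with Bu4NF in wet THF (retention) rejoins the route at 13.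

Further compounds
F1 | step 5 | 4-bromo-5-methyl-2-[(3S)-3-methyl-7-(trimethylsilyl)hept-1-en-6-yn-3-yl]phenol | Cc1cc(O)c([C@@](C=C)(C)CCC#C[Si](C)(C)C)cc1Br
F0 | step 6 | none | none
F2 | step 7 | 4-bromo-2-{(1R,2R,3Z)-3-[bromo(trimethylsilyl)methylidene]-1,2-dimethylcyclopentyl}-5-methylphenol | Cc1cc(O)c([C@]2(C)CC/C(=C(/Br)[Si](C)(C)C)[C@@H]2C)cc1Br
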